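# Proposed synthesis of CNP0129770.0: 5,7-dihydroxy-3-(8-hydroxy-2,2-dimethylchroman-6-yl)-4H-chromen-4-one

## Analysis of the target

The target (C20H18O6) is an isoflavone: a benzopyran-4-one (benzo ring A; pyranone ring C with O1, C2, C3, C4, C4a and C8a) carrying at C3 an aryl ring B (C1' to C6'). A 2,2-dimethyldihydropyran (ring D) is fused to the C4'–C5' edge of ring B through the oxygen on C4'. There is no stereocentre, since the only quaternary sp3 carbon bears two identical methyl groups, so nothing has to be controlled in space. Ring A has the phloroglucinol pattern (O1 on C8a, hydroxyls on C5 and C7), and ring B has three adjacent substituents (hydroxyl on C3', ring D oxygen on C4', ring D methylene on C5'). The sensitive groups are the three phenols (the catechol-type C3' hydroxyl is prone to oxidation), ring C (it opens when hydroxide or alkoxide adds at C2) and the tertiary alkyl aryl ether of ring D (it can ionise under strong Lewis acids). The difficulty is regiochemical and tactical: two electron-rich arenes must be joined through C2–C3–C4 with the carbonyl between two oxygenated carbons of ring A, and the phenols must be unmasked last without harm to rings C and D. The strategy rests on the C4a–C8a edge of ring A: C4a carries the acyl carbon C4, C8a carries O1, and the other neighbour of C4a, C5, carries oxygen. That ortho-acyl phenol pattern is what an alkoxy-substituted aryne gives on insertion into the C–O bond of a carboxylic acid, and one acid can supply C2, C3, C4 and all of rings B and D.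

## Retrosynthetic reasoning

**Unmasking (19 from 18).** The three phenolic O–H bonds of 19 are traced back to O–CH3 bonds in 18. The phenols cannot be free earlier, because they would add to the aryne and quench the organolithium and hydride bases. Methyl ethers are inert to all of these and are already present in purchased 1 and 6, so no protecting-group step is spent. The forward reaction has to cleave three aryl methyl ethers, including the unreactive one on C7, and leave ring D closed.

**Ring C (18 from 14 and 5).** Ring C of 18 is cut at three bonds: O1–C8a, C4–C4a and O1–C2. Cutting there, and not at the C3–C1' bond or at a single bond of ring C, divides the molecule into two halves of similar size. These are acid 14 (C2, C3, C4, rings B and D) and silyl triflate 5 (ring A). The cut also lets the oxygen pattern of ring A decide the regiochemistry. In the forward direction fluoride turns 14 into carboxylate 15 and 5 into aryne 16. The carboxylate oxygen must bond to the aryne carbon remote from the flanking methoxyl, and the aryl anion must take over the acyl group to give phenoxide 17. Phenoxide 17 must then close onto the methoxy-bearing alkene carbon and expel methoxide. The methoxyl on C3 of the acrylic acid puts C2 at the oxidation level of the pyranone, so no dehydrogenation of a chromanone is needed.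

**Aryne precursor (5 from 1).** Silyl triflate 5 is cut at its C–Si and O–S bonds. The ortho relationship of silicon and oxygen derives from the C–Br bond of 2 by way of silyl ether 3: halogen–lithium exchange and migration of silicon from oxygen to carbon give phenoxide 4, which is triflated. Bromophenol 2 comes from 1 by bromination next to the hydroxyl, the position where silicon, and later C4, must sit.

**Acrylic acid (14 from 10 and 11).** Acid 14 is traced to ester 13, and the enol ether O–CH3 bond of 13 to hydroxymethylene ester 12. The C2–C3 bond (isoflavone numbering) of 12 is then cut. It forms by crossed Claisen condensation of arylacetate 10 with the one-carbon ester 11, which cannot enolise. The future C2 is thereby attached at the benzylic carbon of an arylacetic ester, the most accessible nucleophilic position of the ring B fragment.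

**Ring D (10 from 6 and 7).** Ring D of 10 derives from chromene 9 by saturation of its alkene. Chromene 9 is cut at the aryl–CH bond on C5' and at the O–CMe2 bond, leading back to aryl propargyl ether 8. The rearrangement of 8 can only go to C5', since the other ortho carbon carries the methoxyl, so the substitution pattern of 6 fixes the position of ring D. Ether 8 is cut at its O–C bond into phenol 6 and tertiary chloride 7.

## Alternatives that were turned down

**Alternative 1: ring D made last by a propargyl ether Claisen cascade.**
- Disconnection: ring D is cut at the C5'–CH bond and at the O–CMe2 bond, leaving an isoflavone with a free C4' oxygen, which is carried as its 1,1-dimethylpropargyl ether A2.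
- Forward key step: heating A2 in a high-boiling amine solvent should bring about [3,3] shift to C5', 1,5-hydrogen shift and oxa-6π closure to chromene A1. Hydrogenation of A1 would give 18.
- For: the cascade is regiospecific because C3' is blocked. The isoflavone core can come from classical deoxybenzoin chemistry, and every step has close precedent. On the reliability of the individual steps this alternative is stronger than the chosen route.
- Against: the simplest ring is built last on the most valuable material. After the core is made, four operations remain (etherification at a hindered tertiary centre, rearrangement near 190 °C, hydrogenation, demethylation). The hydrogenation must saturate the chromene alkene without touching C2=C3 of ring C. The core must carry one free phenol on C4' beside three masked ones, which costs an extra orthogonal protecting group.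
- Comparison: the chosen route runs the same cascade on the small ester 8, where heat and hydrogenation raise no selectivity issue. Its key step forms three bonds of ring C and joins two halves, so it is convergent where this alternative is linear.

**Alternative 2: O1–C8a closed by displacement of fluoride.**
- Disconnection: only O1–C8a is cut, with fluoride as leaving group, leading to the hydroxymethylene ketone A4 of a 2,4,6-trifluorophenyl ketone.
- Forward key step: a carbonate base in a dipolar aprotic solvent should deprotonate A4, and the enolate oxygen should displace an ortho fluoride, activated by the ortho carbonyl, to give A3.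
- For: the two ortho fluorides are equivalent, so there is no regiochemical question, and the conditions are mild. This ring closure is more certain than the aryne tandem.
- Against: A3 has fluorine where the target has hydroxyl on C5 and C7. Two further fluoride-for-methoxide exchanges would be needed to reach 18. They would be run on a heterocycle whose C2 is itself attacked by alkoxide, and the second exchange is slowed by the donor installed in the first.
- Comparison: the oxidation pattern of ring A is thus built by substitution on the finished, base-sensitive core, at the cost of two extra steps. The chosen route brings both ring A oxygens in with aryne 16 and makes O1 from the carboxylate, so it needs no such exchange.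

**Alternative 3: ring A made by Diels–Alder benzannulation.**
- Disconnection: ring A is cut at C4a–C5 and C8–C8a into the dioxygenated silyl ketene acetal diene A6 and bromopyranone A7.
- Forward key step: A6 should add across the brominated double bond of A7 with its nucleophilic CH2 terminus on the oxygen-bearing carbon (future C8a). Loss of HBr and methanol then aromatises the new ring to A5.
- For: two C–C bonds form, and ring A arrives with the C5 hydroxyl free and the C7 oxygen methylated. One methyl ether fewer has to be cleaved than in 18, which is an advantage over the chosen route.
- Against: a 4-pyranone is a vinylogous ester with aromatic character and a poor dienophile. A7 has a second enone double bond, needs a multistep synthesis of its own, and A6 is moisture-sensitive. A benzene ring that can be bought as 1 is built from scratch. The unreactive C7 methyl ether and the ring B methyl ether still have to be cleaved beside ring D.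
- Comparison: the chosen route takes ring A ready-made, never puts its aromaticity at stake, and joins the halves in one flask.

Key step: step 10

Remark: the methyl ester 6 of homovanillic acid is taken as the purchased form of that acid, and hydroxymethylene ester 12 is drawn as its enol tautomer.

## Route

Step 1
Reactants: 1 3,5-dimethoxyphenol
Product: 2 2-bromo-3,5-dimethoxyphenol
Conditions: NBS (1.0 equiv), CH2Cl2, −78 °C → 23 °C
Reagents that add atoms: N-bromosuccinimide, O=C1CCC(=O)N1Br
Why: Electrophilic aromatic bromination; the two equivalent carbons ortho to the hydroxyl (each para to a methoxyl) are less hindered than C4 between the two methoxyls, and one equivalent at low temperature in a non-polar solvent should limit twofold bromination.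

Step 2
Reactants: 2 2-bromo-3,5-dimethoxyphenol
Product: 3 (2-bromo-3,5-dimethoxyphenoxy)trimethylsilane
Conditions: HMDS, THF, 70 °C; concentrate
Reagents that add atoms: hexamethyldisilazane, C[Si](C)(C)N[Si](C)(C)C
Why: O-silylation of a phenol with a silazane; ammonia is the only by-product, so the moisture-sensitive silyl ether can be used after evaporation.

Step 3
Reactants: 3 (2-bromo-3,5-dimethoxyphenoxy)trimethylsilane
Product: 5 3,5-dimethoxy-2-(trimethylsilyl)phenyl trifluoromethanesulfonate, via lithium 3,5-dimethoxy-2-(trimethylsilyl)phenoxide 4 (not isolated)
Conditions: n-BuLi, THF, −100 °C; then Tf2O, −100 °C → −80 °C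
Reagents that add atoms: trifluoromethanesulfonic anhydride, O=S(=O)(OS(=O)(=O)C(F)(F)F)C(F)(F)F
Why: Bromine–lithium exchange followed by anionic 1,3 O→C silyl migration (retro-Brook rearrangement), driven by formation of the phenoxide, which is O-triflated in the same flask; the aryl methyl ethers do not react with n-BuLi at this temperature.

Step 4
Reactants: 6 methyl 2-(4-hydroxy-3-methoxyphenyl)acetate (methyl homovanillate); 7 3-chloro-3-methylbut-1-yne
Product: 8 methyl 2-[3-methoxy-4-(2-methylbut-3-yn-2-yloxy)phenyl]acetate
Conditions: K2CO3, KI, CuI (cat.), acetone, 56 °C
Reagents that add atoms: none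
Why: O-alkylation of the phenoxide (Williamson-type ether synthesis) by the tertiary propargylic chloride, assisted by monovalent copper through its acetylide so that substitution at the hindered carbon is possible; carbonate does not deprotonate the ester α-carbon.

Step 5
Reactants: 8 methyl 2-[3-methoxy-4-(2-methylbut-3-yn-2-yloxy)phenyl]acetate
Product: 9 methyl 2-(8-methoxy-2,2-dimethyl-2H-chromen-6-yl)acetate
Conditions: PhNEt2, 190 °C
Reagents that add atoms: none
Why: Aromatic propargyl Claisen rearrangement to the only free ortho carbon, then tautomerisation, 1,5-hydrogen shift and oxa-6π electrocyclisation give the 2,2-dimethylchromene; the methoxyl on the other ortho carbon removes any regiochemical choice.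

Step 6
Reactants: 9 methyl 2-(8-methoxy-2,2-dimethyl-2H-chromen-6-yl)acetate
Product: 10 methyl 2-(8-methoxy-2,2-dimethylchroman-6-yl)acetate
Conditions: H2 (1 atm), Pd/C, EtOAc, 23 °C
Reagents that add atoms: none
Why: Catalytic hydrogenation of a cis-disubstituted styrenic alkene; the ester, the aryl ethers and the arene do not react under these conditions.

Step 7
Reactants: 10 methyl 2-(8-methoxy-2,2-dimethylchroman-6-yl)acetate; 11 methyl formate
Product: 12 methyl 3-hydroxy-2-(8-methoxy-2,2-dimethylchroman-6-yl)acrylate (enol tautomer of the α-formyl ester)
Conditions: NaH, HCO2Me (excess), THF, 0 °C → 23 °C; then 1 M HCl, 0 °C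
Reagents that add atoms: none
Why: Crossed Claisen condensation; methyl formate has no α-hydrogen and is the more electrophilic ester, and deprotonation of the product drives the equilibrium.

Step 8
Reactants: 12 methyl 3-hydroxy-2-(8-methoxy-2,2-dimethylchroman-6-yl)acrylate
Product: 13 methyl (E)-3-methoxy-2-(8-methoxy-2,2-dimethylchroman-6-yl)acrylate
Conditions: Me2SO4, K2CO3, DMF, 23 °C
Reagents that add atoms: dimethyl sulfate, COS(=O)(=O)OC
Why: O-alkylation of the ambident enolate by a hard electrophile; the E isomer (methoxyl anti to the ester) should predominate, and the alkene geometry is in any case lost when this carbon becomes C2 of ring C.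

Step 9
Reactants: 13 methyl (E)-3-methoxy-2-(8-methoxy-2,2-dimethylchroman-6-yl)acrylate
Product: 14 (E)-3-methoxy-2-(8-methoxy-2,2-dimethylchroman-6-yl)acrylic acid
Conditions: NaOH, MeOH/THF/H2O, 40 °C; then 1 M HCl to pH 3, 0 °C
Reagents that add atoms: sodium hydroxide, [Na+].[OH-]
Why: Saponification by acyl–oxygen cleavage (BAc2); once the carboxylate has formed, the vinylogous ester is deactivated towards further attack, and brief cold acidification should spare the enol ether.

Step 10
Reactants: 14 (E)-3-methoxy-2-(8-methoxy-2,2-dimethylchroman-6-yl)acrylic acid; 5 3,5-dimethoxy-2-(trimethylsilyl)phenyl trifluoromethanesulfonate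
Product: 18 5,7-dimethoxy-3-(8-methoxy-2,2-dimethylchroman-6-yl)-4H-chromen-4-one, via caesium (E)-3-methoxy-2-(8-methoxy-2,2-dimethylchroman-6-yl)acrylate 15 (not isolated), via 3,5-dimethoxybenzyne 16 (not isolated), via caesium 3,5-dimethoxy-2-[(E)-3-methoxy-2-(8-methoxy-2,2-dimethylchroman-6-yl)acryloyl]phenoxide 17 (not isolated)
Conditions: CsF (4 equiv), 5 (1.5 equiv), THF, 125 °C, sealed tube
Reagents that add atoms: none
Why: Fluoride converts 14 into carboxylate 15 and removes the silyl group of 5, and loss of triflate gives aryne 16. A carboxylate oxygen of 15 adds to the aryne carbon remote from the flanking methoxyl (future C8a), because the developing aryl anion then sits on the carbon next to the inductively withdrawing C–O bond (future C4a); this is the regiochemistry the step needs, and the future C5 methoxyl secures it. The aryl anion attacks the ester carbonyl in a 4-exo-trig sense, and the four-membered alkoxide opens to ortho-acyl phenoxide 17, a net insertion of the aryne into the C–O bond of the acid in which the carboxylate oxygen becomes O1. The phenoxide of 17 closes ring C by 6-endo-trig oxa-Michael addition to the β-methoxy enone, and E1cB loss of methoxide gives the pyranone irreversibly. The closest known reaction type is the CsF-mediated insertion of arynes into carboxylic acids to give ortho-hydroxyaryl ketones, with oxa-Michael closure in the same flask to chromanones from acrylic acids and to flavones from arylpropiolic acids; the β-methoxyl here only adds a leaving group. No stereocentre is formed, and the alkene geometry of 14 is lost in ring C. Chemoselectivity rests on the carbonyl carbon being the only electrophilic site within reach of the in-plane aryl anion, the β-carbon being more remote and deactivated by its methoxyl.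

Step 11
Reactants: 18 5,7-dimethoxy-3-(8-methoxy-2,2-dimethylchroman-6-yl)-4H-chromen-4-one
Product: 19 5,7-dihydroxy-3-(8-hydroxy-2,2-dimethylchroman-6-yl)-4H-chromen-4-one (CNP0129770.0)
Conditions: BBr3 (excess), CH2Cl2, −78 °C → 23 °C; then H2O, 0 °C → 23 °C
Reagents that add atoms: none
Why: Lewis acid cleavage of aryl methyl ethers by bromide attack at the methyl carbon of the boron-complexed ether; the C5 ether goes first through chelation with the C4 carbonyl, the guaiacol-type ring B ether next and the C7 ether last. If the tertiary C–O bond of ring D ionises, only the C4' oxygen can reach that carbon, so re-closure in the acidic aqueous work-up re-forms the same ring.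

## Compound list

1 | 3,5-dimethoxyphenol | COc1cc(O)cc(OC)c1 | starting material
2 | 2-bromo-3,5-dimethoxyphenol | COc1cc(O)c(Br)c(OC)c1 | intermediate
3 | (2-bromo-3,5-dimethoxyphenoxy)trimethylsilane | COc1cc(O[Si](C)(C)C)c(Br)c(OC)c1 | intermediate
4 | lithium 3,5-dimethoxy-2-(trimethylsilyl)phenoxide | COc1cc([O-])c([Si](C)(C)C)c(OC)c1.[Li+] | intermediate (not isolated)
5 | 3,5-dimethoxy-2-(trimethylsilyl)phenyl trifluoromethanesulfonate | COc1cc(OC)c([Si](C)(C)C)c(OS(=O)(=O)C(F)(F)F)c1 | intermediate
6 | methyl 2-(4-hydroxy-3-methoxyphenyl)acetate (methyl homovanillate) | COC(=O)Cc1ccc(O)c(OC)c1 | starting material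
7 | 3-chloro-3-methylbut-1-yne | CC(C)(Cl)C#C | starting material
8 | methyl 2-[3-methoxy-4-(2-methylbut-3-yn-2-yloxy)phenyl]acetate | COC(=O)Cc1ccc(OC(C)(C)C#C)c(OC)c1 | intermediate
9 | methyl 2-(8-methoxy-2,2-dimethyl-2H-chromen-6-yl)acetate | COC(=O)Cc1cc(OC)c2OC(C)(C)C=Cc2c1 | intermediate
10 | methyl 2-(8-methoxy-2,2-dimethylchroman-6-yl)acetate | COC(=O)Cc1cc(OC)c2OC(C)(C)CCc2c1 | intermediate
11 | methyl formate | COC=O | starting material
12 | methyl 3-hydroxy-2-(8-methoxy-2,2-dimethylchroman-6-yl)acrylate (enol tautomer) | COC(=O)C(=CO)c1cc(OC)c2OC(C)(C)CCc2c1 | intermediate
13 | methyl (E)-3-methoxy-2-(8-methoxy-2,2-dimethylchroman-6-yl)acrylate | CO/C=C(/C(=O)OC)c1cc(OC)c2OC(C)(C)CCc2c1 | intermediate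
14 | (E)-3-methoxy-2-(8-methoxy-2,2-dimethylchroman-6-yl)acrylic acid | CO/C=C(/C(=O)O)c1cc(OC)c2OC(C)(C)CCc2c1 | intermediate
15 | caesium (E)-3-methoxy-2-(8-methoxy-2,2-dimethylchroman-6-yl)acrylate | CO/C=C(/C(=O)[O-])c1cc(OC)c2OC(C)(C)CCc2c1.[Cs+] | intermediate (not isolated)
16 | 3,5-dimethoxybenzyne (1,2-didehydro-3,5-dimethoxybenzene) | COC1=CC(OC)=CC#C1 | intermediate (not isolated)
17 | caesium 3,5-dimethoxy-2-[(E)-3-methoxy-2-(8-methoxy-2,2-dimethylchroman-6-yl)acryloyl]phenoxide | CO/C=C(/C(=O)c1c([O-])cc(OC)cc1OC)c1cc(OC)c2OC(C)(C)CCc2c1.[Cs+] | intermediate (not isolated)
18 | 5,7-dimethoxy-3-(8-methoxy-2,2-dimethylchroman-6-yl)-4H-chromen-4-one | COc1cc(OC)c2c(c1)occ(-c1cc(OC)c3OC(C)(C)CCc3c1)c2=O | intermediate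
19 | 5,7-dihydroxy-3-(8-hydroxy-2,2-dimethylchroman-6-yl)-4H-chromen-4-one | CC1(C)CCc2cc(-c3coc4cc(O)cc(O)c4c3=O)cc(O)c2O1 | target

## Step count and least certain steps

Total step count: 11. Longest linear sequence: 8 steps (steps 4 to 11, from 6 to 19); the aryne branch from 1 adds 3 steps and joins at step 10.

**Step 10 (key step).** Three processes could divert it.
- The aryl anion could be protonated by the bifluoride formed from 14 before it transfers the acyl group, so the reaction would stop at O-arylation of the carboxylate.
- Phenoxide 17 could be captured by a second molecule of 16 before it closes.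
- The liberated methoxide could consume 16.

The vinylogous-carbonate character of the ester carbonyl also makes the acyl transfer slower than with simple acids.

Fallback: set out from ester 10 and phenol 1 and return at 18 by the classical deoxybenzoin sequence. Ester 10 would be saponified (NaOH, aqueous MeOH) to 2-(8-methoxy-2,2-dimethylchroman-6-yl)acetic acid F1. Heating F1 with 1 in BF3·OEt2 (Friedel–Crafts acylation through the aryl ester and Fries shift, directed ortho to the hydroxyl by boron chelation) should give 1-(2-hydroxy-4,6-dimethoxyphenyl)-2-(8-methoxy-2,2-dimethylchroman-6-yl)ethan-1-one F2. Condensation of F2 with N,N-dimethylformamide dimethyl acetal in toluene at 100 °C, with ring closure and loss of dimethylamine, should give 18.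

**Step 11.** The tertiary C–O bond of ring D could ionise under the Lewis acid and be captured by bromide (ring opening). The C7 methyl ether, whose oxygen is deactivated by conjugation with the C4 carbonyl, could cleave incompletely under conditions mild enough to spare ring D.

Fallback: set out from 18 and return at 19, giving up the attempt to preserve ring D. Excess BBr3 at 23 °C would be applied until all three methyl ethers are cleaved, and the crude product taken as the ring-opened tertiary bromide 3-[3-(3-bromo-3-methylbutyl)-4,5-dihydroxyphenyl]-5,7-dihydroxy-4H-chromen-4-one F3. Ring D would then be rebuilt in a separate operation by acid-catalysed intramolecular etherification (TsOH·H2O, toluene/dioxane, 80 °C). This can only involve the C4' oxygen and should give 19.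

**Step 1.** Bromination could occur at C4, between the two methoxyls, or twice, since all three free ring carbons are activated.

Fallback: set out from 1 and return at 5 by directed ortho-metalation. Phenol 1 with isopropyl isocyanate (Et3N cat., CH2Cl2) would give 3,5-dimethoxyphenyl N-isopropylcarbamate F4. Transient N-silylation (TBSOTf, TMEDA, Et2O), lithiation with n-BuLi/TMEDA at −78 °C at the carbon flanked by carbamate and methoxyl, quenching with TMSCl and acidic work-up should give 3,5-dimethoxy-2-(trimethylsilyl)phenyl N-isopropylcarbamate F5. Cleavage of the carbamate with DBU and Et2NH in MeCN at 40 °C and triflation of the resulting phenoxide with PhNTf2 in the same flask should give 5.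

**Step 9.** Hydroxide could add at the β-carbon of the vinylogous ester with loss of methoxide and retro-Claisen deformylation. The enol ether could also hydrolyse and decarboxylate during acidification.

Fallback: set out from 13 and return at 18 without hydroxide or acid. Anhydrous cleavage of the methyl ester with KOSiMe3 in THF at 23 °C should precipitate potassium (E)-3-methoxy-2-(8-methoxy-2,2-dimethylchroman-6-yl)acrylate F6. F6 would be filtered, dried and used in place of 14 in step 10 with 5 and CsF. Since no proton is introduced with the carboxylate, this also removes the proton source that threatens the aryl anion in step 10.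

**Step 4.** Dehydrochlorination of the tertiary chloride could outrun substitution at the hindered centre, leaving the phenol unconverted.

Fallback: set out from 6 and return at 9 in one operation by condensing 6 with 3-methylbut-2-enal in the presence of PhB(OH)2 and propionic acid in toluene at reflux with a Dean–Stark trap. The boron-templated ortho-alkylation, ortho-quinone methide formation and oxa-6π closure again can only use C5'. This fallback makes no compound outside the compound list (F0).

## Further compounds

F1 | step 10 | 2-(8-methoxy-2,2-dimethylchroman-6-yl)acetic acid | COc1cc(CC(=O)O)cc2CCC(C)(C)Oc12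
F2 | step 10 | 1-(2-hydroxy-4,6-dimethoxyphenyl)-2-(8-methoxy-2,2-dimethylchroman-6-yl)ethan-1-one | COc1cc(O)c(C(=O)Cc2cc(OC)c3OC(C)(C)CCc3c2)c(OC)c1
F3 | step 11 | 3-[3-(3-bromo-3-methylbutyl)-4,5-dihydroxyphenyl]-5,7-dihydroxy-4H-chromen-4-one | CC(C)(Br)CCc1cc(cc(O)c1O)-c1coc2cc(O)cc(O)c2c1=O
F4 | step 1 | 3,5-dimethoxyphenyl N-isopropylcarbamate | COc1cc(OC)cc(OC(=O)NC(C)C)c1
F5 | step 1 | 3,5-dimethoxy-2-(trimethylsilyl)phenyl N-isopropylcarbamate | COc1cc(OC)c([Si](C)(C)C)c(OC(=O)NC(C)C)c1
F6 | step 9 | potassium (E)-3-methoxy-2-(8-methoxy-2,2-dimethylchroman-6-yl)acrylate | CO/C=C(/C(=O)[O-])c1cc(OC)c2OC(C)(C)CCc2c1.[K+]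
F0 | step 4 | none | none
A1 | alternative 1 | 5,7-dimethoxy-3-(8-methoxy-2,2-dimethyl-2H-chromen-6-yl)-4H-chromen-4-one | COc1cc(OC)c2c(c1)occ(-c1cc(OC)c3OC(C)(C)C=Cc3c1)c2=O
A2 | alternative 1 | 5,7-dimethoxy-3-[3-methoxy-4-(2-methylbut-3-yn-2-yloxy)phenyl]-4H-chromen-4-one | COc1cc(OC)c2c(c1)occ(-c1ccc(OC(C)(C)C#C)c(OC)c1)c2=O
A3 | alternative 2 | 5,7-difluoro-3-(8-methoxy-2,2-dimethylchroman-6-yl)-4H-chromen-4-one | COc1cc(-c2coc3cc(F)cc(F)c3c2=O)cc2CCC(C)(C)Oc12
A4 | alternative 2 | 3-hydroxy-2-(8-methoxy-2,2-dimethylchroman-6-yl)-1-(2,4,6-trifluorophenyl)prop-2-en-1-one | OC=C(C(=O)c1c(F)cc(F)cc1F)c1cc(OC)c2OC(C)(C)CCc2c1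
A5 | alternative 3 | 5-hydroxy-7-methoxy-3-(8-methoxy-2,2-dimethylchroman-6-yl)-4H-chromen-4-one | COc1cc(O)c2c(c1)occ(-c1cc(OC)c3OC(C)(C)CCc3c1)c2=O
A6 | alternative 3 | 1,3-dimethoxy-1-(trimethylsilyloxy)buta-1,3-diene | COC(=C)C=C(OC)O[Si](C)(C)C
A7 | alternative 3 | 3-bromo-5-(8-methoxy-2,2-dimethylchroman-6-yl)-4H-pyran-4-one | COc1cc(cc2CCC(C)(C)Oc12)-c1cocc(Br)c1=O
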